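**Retrosynthetic overview**
- Feature: ring A (C1–C5, C10) has the carbon pattern of a 2,4-dimethylphenol, with C3–O as the phenol oxygen, C4–CH3 ortho and the quaternary C10–CH3 para. Alkylating that para carbon creates C10 and closes ring B (C5–C10). Eudesmane numbering: C3 OAng, C4 OAc/CH3, C5 ring-fusion H, C6=C7, C8=O, C11 OOH.
- Target ⇐ singlet-oxygen ene (C7=C11 → C6=C7, C11–OOH) ⇐ 3-angelate 4-acetate ⇐ 3α,4α-diol (OsO4, α-face) ⇐ 3,7(11)-dien-8-one ⇐ acetone aldol/dehydration at C7 of the Δ3-en-8-one.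
- Δ3-en-8-one ⇐ C3 enol triflate (Li/NH3 sets 5α-H; methylidene → C8=O; formate reduction) ⇐ Δ4-enone ⇐ copper hydride reduction of C1=C2 in dienone 17.
- Dienone 17 ⇐ palladium-catalysed asymmetric dearomative para-allylation (C9–C10) of phenol carbonate 16 ⇐ benzyl bromide 10 + dilithiated 2-methylprop-2-en-1-ol ⇐ 2-bromo-1,3-dimethylbenzene.
- Ring order: ring A is the starting arene; ring B closes in step 10.

Key step: step 10

Assumption: the sense of induction of the ligand in step 10 cannot be predicted with confidence; the ligand enantiomer is chosen in a first screen to deliver (4aS)-17.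

**Route**

Step 1
Reactants: 1 2-bromo-1,3-dimethylbenzene
Product: 2 2-bromo-1,3-dimethyl-4-nitrobenzene
Conditions: HNO3 (1.05 equiv), H2SO4, CH2Cl2, 0 °C
Reagents that add atoms: nitric acid, O[N+](=O)[O-]
Why: Electrophilic aromatic nitration should go to the position ortho to one methyl and para to the other, the site meta to both methyls being far less activated.

Step 2
Reactants: 2 2-bromo-1,3-dimethyl-4-nitrobenzene
Product: 3 3-bromo-2,4-dimethylaniline
Conditions: Fe powder, NH4Cl, EtOH–H2O, 80 °C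
Reagents that add atoms: none
Why: Béchamp-type iron reduction converts the nitro group into the amine without hydrogenolysis of the aryl bromide.

Step 3
Reactants: 3 3-bromo-2,4-dimethylaniline
Product: 5 3-bromo-2,4-dimethylphenol, via diazonium hydrogen sulfate 4 (not isolated)
Conditions: NaNO2, aqueous H2SO4, 0 °C; then run into boiling aqueous H2SO4
Reagents that add atoms: sodium nitrite, [Na+].[O-]N=O (nitrogen of 4 only); sulfuric acid, OS(=O)(=O)O (counter-ion of 4 only); water, O
Why: Diazotisation followed by thermal hydrolysis of the arenediazonium salt replaces NH2 by OH and leaves the bromide in place.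

Step 4
Reactants: 5 3-bromo-2,4-dimethylphenol
Product: 6 (3-bromo-2,4-dimethylphenoxy)tri(propan-2-yl)silane
Conditions: TIPSCl, imidazole, DMF, rt
Reagents that add atoms: chlorotri(propan-2-yl)silane, CC(C)[Si](Cl)(C(C)C)C(C)C
Why: Silylation of the phenol masks the acidic OH for the organolithium steps, the bulky triisopropylsilyl ether resisting alkoxides and organolithiums.

Step 5
Reactants: 6 (3-bromo-2,4-dimethylphenoxy)tri(propan-2-yl)silane
Product: 9 {2,6-dimethyl-3-[tri(propan-2-yl)silyloxy]phenyl}methanol, via aryllithium 7 (not isolated), via aldehyde 8 (not isolated)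
Conditions: n-BuLi, THF, −78 °C; DMF, −78 → 0 °C; then MeOH, NaBH4, 0 °C
Reagents that add atoms: n-butyllithium, [Li]CCCC (lithium of 7 only); N,N-dimethylformamide, CN(C)C=O
Why: Bromine–lithium exchange gives the aryllithium (the silyloxy group is meta, so no silyl migration), Bouveault formylation with DMF gives the aldehyde once methanol collapses the hemiaminal, and borohydride reduces it in the same flask.

Step 6
Reactants: 9 {2,6-dimethyl-3-[tri(propan-2-yl)silyloxy]phenyl}methanol
Product: 10 [3-(bromomethyl)-2,4-dimethylphenoxy]tri(propan-2-yl)silane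
Conditions: CBr4, PPh3, CH2Cl2, 0 °C
Reagents that add atoms: tetrabromomethane, BrC(Br)(Br)Br
Why: Appel bromination displaces the alkoxyphosphonium ion by bromide under neutral conditions that spare the silyl ether.

Step 7
Reactants: 10 [3-(bromomethyl)-2,4-dimethylphenoxy]tri(propan-2-yl)silane; 11 2-methylprop-2-en-1-ol
Product: 13 4-{2,6-dimethyl-3-[tri(propan-2-yl)silyloxy]phenyl}-2-methylidenebutan-1-ol, via dilithiated 2-methylprop-2-en-1-ol 12 (not isolated)
Conditions: 11 (2.5 equiv), n-BuLi (5 equiv), TMEDA, Et2O, 0 °C → rt; then 10, THF, −78 → 0 °C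
Reagents that add atoms: n-butyllithium, [Li]CCCC (lithium of 12 only)
Why: SN2 C-alkylation of the allyl anion of the alcohol dianion by the benzylic bromide forms C6–C7, and because both allyl termini are equivalent CH2 groups only the 2-substituted allylic alcohol can result.

Step 8
Reactants: 13 4-{2,6-dimethyl-3-[tri(propan-2-yl)silyloxy]phenyl}-2-methylidenebutan-1-ol; 14 methyl chloroformate
Product: 15 4-{2,6-dimethyl-3-[tri(propan-2-yl)silyloxy]phenyl}-2-methylidenebutyl methyl carbonate
Conditions: pyridine, CH2Cl2, 0 °C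
Reagents that add atoms: none
Why: Acylation of the primary allylic alcohol by the chloroformate installs the methyl carbonate, the leaving group for π-allyl formation.

Step 9
Reactants: 15 4-{2,6-dimethyl-3-[tri(propan-2-yl)silyloxy]phenyl}-2-methylidenebutyl methyl carbonate
Product: 16 4-(3-hydroxy-2,6-dimethylphenyl)-2-methylidenebutyl methyl carbonate
Conditions: Bu4NF (1.1 equiv), AcOH (1.2 equiv), THF, 0 °C
Reagents that add atoms: none
Why: Fluoride-mediated desilylation of the aryl silyl ether frees the phenol, the acetic acid buffer protonating the phenoxide so that it does not attack the carbonate.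

Step 10
Reactants: 16 4-(3-hydroxy-2,6-dimethylphenyl)-2-methylidenebutyl methyl carbonate
Product: 17 (4aS)-1,4a-dimethyl-6-methylidene-5,6,7,8-tetrahydronaphthalen-2(4aH)-one
Conditions: Pd2(dba)3·CHCl3 (2.5 mol%), N,N'-(trans-cyclohexane-1,2-diyl)bis[2-(diphenylphosphanyl)benzamide] (7.5 mol%; the enantiomer that gives the (4aS) product), CH2Cl2 (0.01 M), rt
Reagents that add atoms: none
Why: Proposed new method: zerovalent palladium ionises the allylic carbonate to a cationic 2-substituted π-allyl complex, the expelled methyl carbonate loses CO2 to methoxide, which deprotonates the phenol, and the phenolate attacks the allyl terminus C9 through its para carbon C10 on the face away from palladium, a dienone resulting because the methyl group on C10 blocks rearomatisation. The closest known reaction types are the palladium-catalysed intramolecular ipso-Friedel–Crafts allylic alkylation of para-tethered phenols to spirocyclohexadienones and the Tsuji–Trost asymmetric allylic alkylation of prochiral enolates with this ligand class; new here is the fused closure from a meta tether onto a methyl-bearing para carbon. Ring B (C5–C10) closes in a 6-exo mode, C8 staying in the ring and the far allyl terminus becoming the exocyclic methylidene, and since both termini are CH2 groups either one gives the same ring. The single new stereocentre C10 is controlled by the chiral ligand, whose amide-walled pocket around the allyl unit makes the two faces of the tethered phenolate diastereotopic in the bond-forming transition state. The step needs para-C-alkylation to win over ortho-C- and O-alkylation: C10 carries the larger coefficient and is flanked by the unsubstituted C1 whereas C4 is wedged between the C–O carbon and the tether carbon, intramolecular O-alkylation would need an eight-membered meta-bridged ring, and intermolecular O-allylation is held back by dilution and is reversible under the catalyst.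

Step 11
Reactants: 17 (4aS)-1,4a-dimethyl-6-methylidene-5,6,7,8-tetrahydronaphthalen-2(4aH)-one
Product: 19 (4aR)-1,4a-dimethyl-6-methylidene-4,4a,5,6,7,8-hexahydronaphthalen-2(3H)-one, via silyl dienol ether 18 (not isolated)
Conditions: [(Ph3P)CuH]6 (3 mol%), PhMe2SiH (1.3 equiv), toluene, rt; then 1 M HCl, THF, 0 °C
Reagents that add atoms: dimethyl(phenyl)silane, C[SiH](C)c1ccccc1 (silyl group of 18 only)
Why: Copper hydride-catalysed 1,4-hydrosilylation delivers hydride to C1, the only β-carbon bearing hydrogen, leaving the fully substituted C4=C5 enone and the unactivated methylidene untouched, and acid hydrolysis of the dienol silyl ether protonates C2 to give the Δ4-enone; a polar hydride is chosen because a dissolving-metal radical anion of 17 could expel the allylic C9 with rearomatisation (the C10 descriptor changes from S to R by priority only).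

Step 12
Reactants: 19 (4aR)-1,4a-dimethyl-6-methylidene-4,4a,5,6,7,8-hexahydronaphthalen-2(3H)-one
Product: 21 (4aR,8aR)-1,4a-dimethyl-6-methylidene-3,4,4a,5,6,7,8,8a-octahydronaphthalen-2-yl trifluoromethanesulfonate, via lithium enolate 20 (not isolated)
Conditions: Li (2.1 equiv), NH3(l)–THF, t-BuOH (1.0 equiv), −78 °C; NH3 evaporated; PhNTf2, THF, 0 °C → rt
Reagents that add atoms: lithium, [Li] (in 20 only); N-phenylbis(trifluoromethanesulfonimide), O=S(=O)(N(c1ccccc1)S(=O)(=O)C(F)(F)F)C(F)(F)F
Why: Birch-type dissolving-metal reduction of the enone protonates C5 axially under stereoelectronic control to give the trans ring fusion (5α-H, 5R), and the regiodefined C3 lithium enolate is trapped on oxygen as the enol triflate, the isolated methylidene being inert.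

Step 13
Reactants: 21 (4aR,8aR)-1,4a-dimethyl-6-methylidene-3,4,4a,5,6,7,8,8a-octahydronaphthalen-2-yl trifluoromethanesulfonate
Product: 22 (4aR,8aR)-1,4a-dimethyl-6-oxo-3,4,4a,5,6,7,8,8a-octahydronaphthalen-2-yl trifluoromethanesulfonate
Conditions: OsO4 (2 mol%), NaIO4 (3 equiv), 2,6-lutidine, dioxane–H2O, rt
Reagents that add atoms: sodium periodate, [Na+].[O-]I(=O)(=O)=O; water, O
Why: Lemieux–Johnson oxidation cleaves the electron-rich, unhindered 1,1-disubstituted methylidene to the C8 ketone, the tetrasubstituted electron-poor enol triflate alkene being inert to OsO4.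

Step 14
Reactants: 22 (4aR,8aR)-1,4a-dimethyl-6-oxo-3,4,4a,5,6,7,8,8a-octahydronaphthalen-2-yl trifluoromethanesulfonate
Product: 23 (4aR,8aR)-5,8a-dimethyl-3,4,4a,7,8,8a-hexahydronaphthalen-2(1H)-one
Conditions: Pd(OAc)2 (5 mol%), PPh3 (10 mol%), HCO2H, n-Bu3N, DMF, 60 °C
Reagents that add atoms: none
Why: Palladium-catalysed formate reduction of the enol triflate (oxidative addition to zerovalent palladium, formate exchange, decarboxylation, reductive elimination) replaces OTf by H and leaves the C3=C4 alkene where the enolate placed it, the ketone being tolerated.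

Step 15
Reactants: 23 (4aR,8aR)-5,8a-dimethyl-3,4,4a,7,8,8a-hexahydronaphthalen-2(1H)-one; 24 acetone
Product: 26 (4aR,8aR)-3-(2-hydroxypropan-2-yl)-5,8a-dimethyl-3,4,4a,7,8,8a-hexahydronaphthalen-2(1H)-one, via lithium enolate 25 (not isolated)
Conditions: LiN(i-Pr)2, THF, −78 °C; then 24, −78 °C; AcOH quench at −78 °C
Reagents that add atoms: lithium diisopropylamide, [Li]N(C(C)C)C(C)C (lithium of 25 only)
Why: Kinetic deprotonation occurs at C7, the α-methylene remote from the quaternary C10 (C9 is neopentyl), and the lithium enolate adds to acetone in a directed aldol reaction, the new C7 centre (either epimer) being destroyed in the next step.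

Step 16
Reactants: 26 (4aR,8aR)-3-(2-hydroxypropan-2-yl)-5,8a-dimethyl-3,4,4a,7,8,8a-hexahydronaphthalen-2(1H)-one
Product: 28 (4aR,8aR)-5,8a-dimethyl-3-(propan-2-ylidene)-3,4,4a,7,8,8a-hexahydronaphthalen-2(1H)-one, via mesylate 27 (not isolated)
Conditions: MsCl, Et3N, catalytic DMAP, CH2Cl2, 0 °C; then DBU, rt
Reagents that add atoms: methanesulfonyl chloride, CS(=O)(=O)Cl (mesyl group of 27 only)
Why: Mesylation of the tertiary aldol hydroxyl followed by E1cB elimination through the C7 enolate gives the conjugated tetrasubstituted C7=C11 enone, DBU also drawing any isopropenyl isomer into conjugation.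

Step 17
Reactants: 28 (4aR,8aR)-5,8a-dimethyl-3-(propan-2-ylidene)-3,4,4a,7,8,8a-hexahydronaphthalen-2(1H)-one
Product: 29 (3R,4S,5R,10R)-3,4-dihydroxyeudesm-7(11)-en-8-one (3α,4α-diol)
Conditions: OsO4 (2 mol%), NMO, acetone–H2O, rt
Reagents that add atoms: N-methylmorpholine N-oxide, C[N+]1([O-])CCOCC1; water, O
Why: Catalytic OsO4 syn-dihydroxylation selects the isolated trisubstituted C3=C4 over the electron-poor tetrasubstituted enone alkene and should approach from the α-face, anti to the axial C10 methyl that lies 1,3-diaxial over C4, setting 3R and 4S together.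

Step 18
Reactants: 29 (3R,4S,5R,10R)-3,4-dihydroxyeudesm-7(11)-en-8-one; 30 angelic acid
Product: 32 (3R,4S,5R,10R)-4-hydroxy-8-oxoeudesm-7(11)-en-3-yl (2Z)-2-methylbut-2-enoate, via mixed anhydride 31 (not isolated)
Conditions: 30, 2,4,6-Cl3C6H2COCl, Et3N, toluene, rt; then 29, 80 °C
Reagents that add atoms: 2,4,6-trichlorobenzoyl chloride, O=C(Cl)c1c(Cl)cc(Cl)cc1Cl (aroyl part of 31 only)
Why: Yamaguchi-type mixed-anhydride esterification directs the secondary C3 hydroxyl to the unshielded angeloyl carbonyl while the tertiary C4 hydroxyl stays free, and the absence of a nucleophilic acyl-transfer catalyst should keep the Z alkene from isomerising to the tiglate.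

Step 19
Reactants: 32 (3R,4S,5R,10R)-4-hydroxy-8-oxoeudesm-7(11)-en-3-yl (2Z)-2-methylbut-2-enoate
Product: 33 (3R,4S,5R,10R)-4-acetoxy-8-oxoeudesm-7(11)-en-3-yl (2Z)-2-methylbut-2-enoate
Conditions: Ac2O, DMAP, Et3N, CH2Cl2, 40 °C
Reagents that add atoms: acetic anhydride, CC(=O)OC(C)=O
Why: Steglich-type DMAP-catalysed acetylation through the N-acetylpyridinium ion is forceful enough for the equatorial tertiary C4 hydroxyl and does not disturb the preformed angelate.

Step 20
Reactants: 33 (3R,4S,5R,10R)-4-acetoxy-8-oxoeudesm-7(11)-en-3-yl (2Z)-2-methylbut-2-enoate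
Product: 34 (3R,4S,5R,10R)-4-acetoxy-11-hydroperoxy-8-oxoeudesm-6-en-3-yl (2Z)-2-methylbut-2-enoate (CNP0225062.1)
Conditions: O2, hν (visible light), catalytic tetraphenylporphyrin, CH2Cl2, 0 °C
Reagents that add atoms: oxygen, O=O
Why: Schenck ene reaction: singlet oxygen bonds to the β-carbon C11 of the s-cis-locked tetrasubstituted enone and takes the allylic hydrogen from C6, the group geminal to the carbonyl, so the double bond moves to C6=C7 in conjugation with C8=O without creating a stereocentre, while the electron-poor angelate alkene should react far more slowly.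

**Compound list**
1 | 2-bromo-1,3-dimethylbenzene | Cc1cccc(C)c1Br | starting material
2 | 2-bromo-1,3-dimethyl-4-nitrobenzene | Cc1ccc([N+](=O)[O-])c(C)c1Br | intermediate
3 | 3-bromo-2,4-dimethylaniline | Cc1ccc(N)c(C)c1Br | intermediate
4 | 3-bromo-2,4-dimethylbenzenediazonium hydrogen sulfate | Cc1ccc([N+]#N)c(C)c1Br.OS(=O)(=O)[O-] | intermediate (not isolated)
5 | 3-bromo-2,4-dimethylphenol | Cc1ccc(O)c(C)c1Br | intermediate
6 | (3-bromo-2,4-dimethylphenoxy)tri(propan-2-yl)silane | Cc1ccc(O[Si](C(C)C)(C(C)C)C(C)C)c(C)c1Br | intermediate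
7 | {2,6-dimethyl-3-[tri(propan-2-yl)silyloxy]phenyl}lithium | Cc1ccc(O[Si](C(C)C)(C(C)C)C(C)C)c(C)c1[Li] | intermediate (not isolated)
8 | 2,6-dimethyl-3-[tri(propan-2-yl)silyloxy]benzaldehyde | Cc1ccc(O[Si](C(C)C)(C(C)C)C(C)C)c(C)c1C=O | intermediate (not isolated)
9 | {2,6-dimethyl-3-[tri(propan-2-yl)silyloxy]phenyl}methanol | Cc1ccc(O[Si](C(C)C)(C(C)C)C(C)C)c(C)c1CO | intermediate
10 | [3-(bromomethyl)-2,4-dimethylphenoxy]tri(propan-2-yl)silane | Cc1ccc(O[Si](C(C)C)(C(C)C)C(C)C)c(C)c1CBr | intermediate
11 | 2-methylprop-2-en-1-ol | CC(=C)CO | starting material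
12 | dilithiated 2-methylprop-2-en-1-ol, lithium 2-(lithiomethyl)prop-2-en-1-olate | [Li]CC(=C)CO[Li] | intermediate (not isolated)
13 | 4-{2,6-dimethyl-3-[tri(propan-2-yl)silyloxy]phenyl}-2-methylidenebutan-1-ol | Cc1ccc(O[Si](C(C)C)(C(C)C)C(C)C)c(C)c1CCC(=C)CO | intermediate
14 | methyl chloroformate | COC(=O)Cl | starting material
15 | 4-{2,6-dimethyl-3-[tri(propan-2-yl)silyloxy]phenyl}-2-methylidenebutyl methyl carbonate | Cc1ccc(O[Si](C(C)C)(C(C)C)C(C)C)c(C)c1CCC(=C)COC(=O)OC | intermediate
16 | 4-(3-hydroxy-2,6-dimethylphenyl)-2-methylidenebutyl methyl carbonate | Cc1ccc(O)c(C)c1CCC(=C)COC(=O)OC | intermediate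
17 | (4aS)-1,4a-dimethyl-6-methylidene-5,6,7,8-tetrahydronaphthalen-2(4aH)-one | CC1=C2CCC(=C)C[C@@]2(C)C=CC1=O | intermediate
18 | {[(4aR)-1,4a-dimethyl-6-methylidene-4,4a,5,6,7,8-hexahydronaphthalen-2-yl]oxy}dimethyl(phenyl)silane | CC1=C2CCC(=C)C[C@@]2(C)CC=C1O[Si](C)(C)c1ccccc1 | intermediate (not isolated)
19 | (4aR)-1,4a-dimethyl-6-methylidene-4,4a,5,6,7,8-hexahydronaphthalen-2(3H)-one | CC1=C2CCC(=C)C[C@@]2(C)CCC1=O | intermediate
20 | lithium (4aR,8aR)-1,4a-dimethyl-6-methylidene-3,4,4a,5,6,7,8,8a-octahydronaphthalen-2-olate | CC1=C(O[Li])CC[C@]2(C)CC(=C)CC[C@@H]12 | intermediate (not isolated)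
21 | (4aR,8aR)-1,4a-dimethyl-6-methylidene-3,4,4a,5,6,7,8,8a-octahydronaphthalen-2-yl trifluoromethanesulfonate | CC1=C(OS(=O)(=O)C(F)(F)F)CC[C@]2(C)CC(=C)CC[C@@H]12 | intermediate
22 | (4aR,8aR)-1,4a-dimethyl-6-oxo-3,4,4a,5,6,7,8,8a-octahydronaphthalen-2-yl trifluoromethanesulfonate | CC1=C(OS(=O)(=O)C(F)(F)F)CC[C@]2(C)CC(=O)CC[C@@H]12 | intermediate
23 | (4aR,8aR)-5,8a-dimethyl-3,4,4a,7,8,8a-hexahydronaphthalen-2(1H)-one | CC1=CCC[C@]2(C)CC(=O)CC[C@@H]12 | intermediate
24 | acetone | CC(C)=O | starting material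
25 | lithium (4aR,8aR)-5,8a-dimethyl-1,4,4a,7,8,8a-hexahydronaphthalen-2-olate | CC1=CCC[C@]2(C)CC(O[Li])=CC[C@@H]12 | intermediate (not isolated)
26 | (4aR,8aR)-3-(2-hydroxypropan-2-yl)-5,8a-dimethyl-3,4,4a,7,8,8a-hexahydronaphthalen-2(1H)-one (C7 epimers, eudesmane numbering) | CC1=CCC[C@]2(C)CC(=O)C(C(C)(C)O)C[C@@H]12 | intermediate
27 | 2-[(4aR,8aR)-5,8a-dimethyl-2-oxo-1,2,3,4,4a,7,8,8a-octahydronaphthalen-3-yl]propan-2-yl methanesulfonate | CC1=CCC[C@]2(C)CC(=O)C(C(C)(C)OS(C)(=O)=O)C[C@@H]12 | intermediate (not isolated)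
28 | (4aR,8aR)-5,8a-dimethyl-3-(propan-2-ylidene)-3,4,4a,7,8,8a-hexahydronaphthalen-2(1H)-one, (5R,10R)-eudesma-3,7(11)-dien-8-one | CC1=CCC[C@]2(C)CC(=O)C(=C(C)C)C[C@@H]12 | intermediate
29 | (3R,4S,5R,10R)-3,4-dihydroxyeudesm-7(11)-en-8-one | O[C@@H]1CC[C@]2(C)CC(=O)C(=C(C)C)C[C@H]2[C@]1(C)O | intermediate
30 | angelic acid, (2Z)-2-methylbut-2-enoic acid | C/C=C(/C)C(=O)O | starting material
31 | (2Z)-2-methylbut-2-enoic 2,4,6-trichlorobenzoic anhydride | C/C=C(/C)C(=O)OC(=O)c1c(Cl)cc(Cl)cc1Cl | intermediate (not isolated)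
32 | (3R,4S,5R,10R)-4-hydroxy-8-oxoeudesm-7(11)-en-3-yl (2Z)-2-methylbut-2-enoate | C/C=C(/C)C(=O)O[C@@H]1CC[C@]2(C)CC(=O)C(=C(C)C)C[C@H]2[C@]1(C)O | intermediate
33 | (3R,4S,5R,10R)-4-acetoxy-8-oxoeudesm-7(11)-en-3-yl (2Z)-2-methylbut-2-enoate | C/C=C(/C)C(=O)O[C@@H]1CC[C@]2(C)CC(=O)C(=C(C)C)C[C@H]2[C@]1(C)OC(C)=O | intermediate
34 | (1S,2R,4aR,8aR)-1-(acetyloxy)-7-(2-hydroperoxypropan-2-yl)-1,4a-dimethyl-6-oxo-1,2,3,4,4a,5,6,8a-octahydronaphthalen-2-yl (2Z)-2-methylbut-2-enoate | C/C=C(/C)C(=O)O[C@@H]1CC[C@]2(C)CC(=O)C(C(C)(C)OO)=C[C@H]2[C@]1(C)OC(C)=O | target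

**Step count and risks**

Total step count: 20. Longest linear sequence: 20 steps (1 → 34).

Steps most likely to fail:

1. Step 10 (key step, new for this substrate class). Ortho-C-alkylation at C4 or intermolecular O-allylation may compete with the para closure, and the ligand may discriminate the two faces of the phenolate poorly. Fallback from 13, returning at 17, by known chemistry: chlorination of 13 (N-chlorosuccinimide, PPh3, CH2Cl2, 0 °C) gives {3-[3-(chloromethyl)but-3-en-1-yl]-2,4-dimethylphenoxy}tri(propan-2-yl)silane F1. Buffered desilylation (Bu4NF, AcOH) gives 3-[3-(chloromethyl)but-3-en-1-yl]-2,4-dimethylphenol F2. Classical base-mediated intramolecular para-C-alkylation of the phenolate (KOt-Bu, t-BuOH, high dilution, 60 °C) gives racemic 1,4a-dimethyl-6-methylidene-5,6,7,8-tetrahydronaphthalen-2(4aH)-one F3. Preparative HPLC on a chiral stationary phase then delivers the (4aS) enantiomer 17.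

2. Step 20. Singlet oxygen may also attack the angelate alkene, hydrogen may be taken from the C11 methyls instead of C6, and the hydroperoxide may degrade on prolonged irradiation. Fallback from 29, returning at 34, with the ene reaction run before any other alkene is present: photooxygenation of 29 (O2, hν, tetraphenylporphyrin) gives (3R,4S,5R,10R)-11-hydroperoxy-3,4-dihydroxyeudesm-6-en-8-one F4. Selective silylation of the more acidic and unhindered OOH (TBSCl, imidazole, DMF, 0 °C) gives the tert-butyldimethylsilyl peroxide diol F5. Angeloylation as in step 18 gives the silyl peroxide 3-angelate F6, and acetylation as in step 19 gives the silyl peroxide 3-angelate 4-acetate F7. Desilylation (HF·pyridine, THF, 0 °C) gives 34.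

3. Step 18. Acylation of the hindered axial C3 hydroxyl may be slow, and forcing it may isomerise the angeloyl unit to the tiglate. Fallback from 29, returning at 32, builds the Z alkene after the ester bond: acylation of 29 with 2-[bis(2,2,2-trifluoroethoxy)phosphoryl]propanoic acid (DCC, catalytic DMAP, CH2Cl2; no alkene geometry at stake, so it can be forced) gives (3R,4S,5R,10R)-4-hydroxy-8-oxoeudesm-7(11)-en-3-yl 2-[bis(2,2,2-trifluoroethoxy)phosphoryl]propanoate F8. Still–Gennari olefination with acetaldehyde (KN(SiMe3)2, 18-crown-6, THF, −78 °C) should give the (Z)-2-methylbut-2-enoate 32.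

**Further compounds**
F1 | step 10 | {3-[3-(chloromethyl)but-3-en-1-yl]-2,4-dimethylphenoxy}tri(propan-2-yl)silane | Cc1ccc(O[Si](C(C)C)(C(C)C)C(C)C)c(C)c1CCC(=C)CCl
F2 | step 10 | 3-[3-(chloromethyl)but-3-en-1-yl]-2,4-dimethylphenol | Cc1ccc(O)c(C)c1CCC(=C)CCl
F3 | step 10 | racemic 1,4a-dimethyl-6-methylidene-5,6,7,8-tetrahydronaphthalen-2(4aH)-one | CC1=C2CCC(=C)CC2(C)C=CC1=O
F4 | step 20 | (3R,4S,5R,10R)-11-hydroperoxy-3,4-dihydroxyeudesm-6-en-8-one | O[C@@H]1CC[C@]2(C)CC(=O)C(C(C)(C)OO)=C[C@H]2[C@]1(C)O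
F5 | step 20 | (3R,4S,5R,10R)-11-(tert-butyldimethylsilylperoxy)-3,4-dihydroxyeudesm-6-en-8-one | O[C@@H]1CC[C@]2(C)CC(=O)C(C(C)(C)OO[Si](C)(C)C(C)(C)C)=C[C@H]2[C@]1(C)O
F6 | step 20 | (3R,4S,5R,10R)-11-(tert-butyldimethylsilylperoxy)-4-hydroxy-8-oxoeudesm-6-en-3-yl (2Z)-2-methylbut-2-enoate | C/C=C(/C)C(=O)O[C@@H]1CC[C@]2(C)CC(=O)C(C(C)(C)OO[Si](C)(C)C(C)(C)C)=C[C@H]2[C@]1(C)O
F7 | step 20 | (3R,4S,5R,10R)-4-acetoxy-11-(tert-butyldimethylsilylperoxy)-8-oxoeudesm-6-en-3-yl (2Z)-2-methylbut-2-enoate | C/C=C(/C)C(=O)O[C@@H]1CC[C@]2(C)CC(=O)C(C(C)(C)OO[Si](C)(C)C(C)(C)C)=C[C@H]2[C@]1(C)OC(C)=O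
F8 | step 18 | (3R,4S,5R,10R)-4-hydroxy-8-oxoeudesm-7(11)-en-3-yl 2-[bis(2,2,2-trifluoroethoxy)phosphoryl]propanoate | CC(C(=O)O[C@@H]1CC[C@]2(C)CC(=O)C(=C(C)C)C[C@H]2[C@]1(C)O)P(=O)(OCC(F)(F)F)OCC(F)(F)F
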